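## Structural features

The target is a spiro[5.5]undecane of the chamigrane type. In the numbering used for every spiro compound below, ring B is C1–C5 plus the spiro carbon C6, ring A is C6–C11, and C15 is the methylene carbon. Ring B is a cyclohexene with the exocyclic methylene on C1, a doubly allylic secondary alcohol on C2, the C3=C4 vinyl bromide and the gem-dimethyl carbon C5. Ring A is saturated and carries a tertiary chloride with a methyl group on C9 and a secondary bromide on C10. The rings share only C6, a quaternary carbon flanked by the quaternary C5 and the sp2 carbon C1. C9 and C10 are adjacent stereocentres (Cl trans to Br, methyl cis to Br); C10 is 1,3 to C6 with bromine cis to C5; C2 stands alone on ring B. The fragile groups are the bis-allylic alcohol (ionisation), the cross-conjugated methylene, the vinyl bromide (metals, hydride) and the vicinal tertiary chloride and secondary bromide (elimination, halide shift); both halogens are equatorial because C5 must be equatorial on ring A, which helps them. The real difficulty is that C6 has to be built next to C5 as one enantiomer, and that it is a stereocentre only while the two arms of ring A differ, so any intermediate with a symmetrical ring A erases it. The key step uses the fact that C6 is α to C1, which can stay a ketone until late, and that C9 is 1,4 to C6 across ring A: C7–C8–C9–C10 is then a 3-oxobutyl unit and C11 a formyl carbon on C6.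

## Logic of the disconnections

**15 to 14.** The C2–H bond is cut, so the carbinol goes back to a ketone. C2 lies between two alkenes and sees two nearly identical ring A arms at C6, so no substrate control can be expected and a reagent-controlled reduction is placed last. This removes one stereocentre and keeps the ionisable bis-allylic alcohol out of every acidic step. The forward step needs a catalyst that tells the fully substituted C1 from the CH carbon C3 and adds hydride 1,2.

**14 to 13.** The C4–Br bond is cut; C4 becomes a carbonyl and the C2 ketone becomes a methyl enol ether. A β-bromo enone is the retron of a vinylogous ester, and the position of the methyl ether decides that bromine goes to C4 and the ketone to C2. Ring B becomes a pattern traceable to a 1,3-dione. The forward step must activate the C4 carbonyl next to C5 without touching the exocyclic alkene or the alkyl halides.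

**13 to 12.** The C1=C15 bond is cut. C15 is the only carbon that the annulation pieces do not supply, and C1 as a ketone is what makes C6 acidic earlier. The forward step must methylenate a neopentyl ketone in preference to the vinylogous ester carbonyl C4, without base.

**12 to 11 to 10.** The C9–Cl bond is cut, then the C9–CH3 bond. A tertiary chloride trans to a neighbouring bromide is what chloride opening of a C9–C10 bromonium ion gives, and a β-bromo tertiary alcohol generates that ion on ionisation. C9 therefore derives from C10 alone, and the alcohol comes from methyl addition to an α-bromo ketone. The stereochemical problem of ring A shrinks to C10 in 10. The forward steps need ionisation without elimination, chloride capture anti to bromine, and methyl addition to C9 only.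

**10 to 8 (through 9).** The C10–Br and C11–H bonds are cut. The enone gives a regiodefined enol derivative at C9/C10, and the equatorial bromide cis to C5 is the thermodynamic epimer. Only C6 is left as a stereocentre. The forward step must deliver hydride to C11 of ring A only and must not let the enol derivative move to C8, because that isomer belongs to the enantiomeric series and the free C9 ketone has no stereocentre at all.

**8 to 5 and 6 (through 7).** The C10=C11 bond (aldol condensation) and the C6–C7 bond (Michael addition) are cut. Ring A and the quaternary stereocentre disappear together, leaving two achiral pieces. The forward step needs enantioface selection at the planar C6 enol by a catalyst, the aldehyde as the only aldol acceptor, and no nucleophilic amine or alkoxide.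

**5 to 3 and 4.** The C6–C11 bond is cut. The formyl group acidifies C6, supplies C11 and blocks nothing else. The forward step is C-formylation at a neopentyl carbon; a formate whose alkoxide is a poor nucleophile is chosen so that the C2 methoxy group is not exchanged.

**3 to 2 to 1.** The C1=O bond is traced to a C–H oxidation and the O–CH3 bond to enol ether formation. The allylic methylene of 2 is the only activated C–H position, and the enol ether forms at the carbonyl remote from the gem-dimethyl group. The forward steps need that regiochemistry and an oxidation that stops at the ene-dione, which cannot tautomerise to a hydroquinone because C5 is quaternary.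

## Other disconnections considered

**Alternative 1:** The cut is C6–C11, made while ring B is a cross-conjugated bromodienone.
- Forward key step: EtAlCl2 binds the C2 carbonyl of dienone A1. The terminal alkene carbon C11 of the tethered tertiary allylsilane adds to the β-carbon C6 (intramolecular Sakurai-type conjugate addition through a six-membered chair, electrophile anti to silicon), and silicon leaves from C9 to give spiro bromoenone A2 with the C9=C10 alkene.
- In favour: the C5–C6 vicinal quaternary pair is closed intramolecularly, which for this congested bond is the better arrangement than the bimolecular Michael addition of the chosen plan. A2 already has C4–Br, the C2 ketone and the C9 methyl on an alkene ready for bromochlorination, so it should reach 14 in about two operations (bromochlorination, α-methylenation at C1) against five from 8.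
- Against: the C6 configuration must come from a stoichiometric, enantioenriched silicon-bearing quaternary stereocentre at C9 of A1 (drawn (R) on the anti-SE2′ chair model), so the asymmetric quaternary-carbon problem is moved, not removed, and A1 needs a longer assembly. A 4,4-dimethylcyclohexadienone under a strong Lewis acid can rearrange by methyl shift toward a phenol, and protodesilylation competes. The bromochlorination of A2 must find the right alkene face without the thermodynamic correction open to an α-bromo ketone.
- Comparison: both plans arrive at the same dienone 14. The chosen plan uses a catalytic chiral controller where this one uses a stoichiometric one, while this one forms the hindered bond more reliably. It is shorter after the key step and longer before it, so the totals should be similar.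

**Alternative 2:** The cut is C9–C10, made with ring B complete.
- Forward key step: proline condenses with one 3-oxobutyl arm of diketone A3 to an enamine, whose α-carbon C10 adds to the C9 carbonyl of the other arm (6-enolexo) to give ketol A4.
- In favour: three stereocentres (C6, C9, C10) arise in one operation with an inexpensive catalyst, which is better than anything in the chosen plan in stereocentres per step. C9 receives its methyl and oxygen together without an organometallic reagent. Ring B is finished first, so no late choice between ring B carbonyls arises.
- Against: the two arms of A3 differ only through the remote C2 centre and the unsymmetrical ring B, so the catalyst alone must pick the arm (this choice is the C6 configuration) and the more substituted enamine. A4 has an acetyl group where bromine is needed and a hydroxyl where chlorine is needed. Both must be exchanged with net retention: Baeyer–Villiger oxidation followed by a double inversion at a hindered secondary carbon, and a tertiary substitution with no neighbouring bromine to steer it. Two carbons are discarded and the peracid would meet the exocyclic alkene. The bis-allylic silyl ether, the diene and the vinyl bromide must survive all of this, and A3 needs two C–C bonds at C6 next to C5 instead of one.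
- Comparison: the two plans are equal in using an organocatalyst at the key step. This one is better in stereocentres set per step and worse in the exchanges that follow (at least five operations after A4) and in exposing the fragile ring B early, whereas the chosen plan keeps ring B as an ene-dione until the last three steps.

**Alternative 3:** The cut is C4–C5, closing ring B onto a preformed ring A.
- Forward key step: Fe(acac)3/PhSiH3 delivers a hydrogen atom to the isopropenyl group of A5. The tertiary C5 radical adds 6-endo to the dibrominated carbon C4 of the enone, and loss of a bromine atom from the resulting α-keto radical gives bromoenone A6.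
- In favour: addition of a tertiary radical to an alkene is the most tolerant way to join two fully substituted carbons, and on that point it is better than the polar Michael addition of the chosen plan. The vinyl bromide appears in the same step. A5 is assembled on a symmetrical cyclohexanone ketal by chemistry with no stereochemical demands.
- Against: A6 is achiral, because C6 is not a stereocentre while ring A is symmetrical. The absolute configuration is postponed to a desymmetrisation of the C9 ketone, for instance an enantioselective bromination at C10 that would have to set C6 and C10 together across three bonds. The radical must prefer 6-endo to 5-exo closure and must not be reduced, and the iron hydride can debrominate.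
- Comparison: the chosen plan makes C6 a stereocentre in the ring-forming step, this one afterwards. Steric tolerance favours the radical route and enantiocontrol precedent favours the ionic one. Step economy is about equal, since ketal removal, desymmetrising bromination, methyl addition, chlorination, methylenation and reduction remain after A6.

Key step: step 4

Assumption: a single antipode of the amine–thiourea catalyst is used in step 4; which antipode leads to (S)-7 and (R)-8 cannot be predicted with confidence and is to be fixed in a first analytical run, both antipodes being commercial.

Remark: the arrangement in space at C6 is the same in 7 to 15. Its descriptor reads S in 7, R in 8–12 and S in 13–15 only because the ranking of the four neighbours changes.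

## Route

Step 1
Reactants: 1 4,4-dimethylcyclohexane-1,3-dione
Product: 2 3-methoxy-6,6-dimethylcyclohex-2-en-1-one
Conditions: MeOH, p-TsOH·H2O (5 mol %), 3 Å MS, 40 °C
Reagents that add atoms: methanol, CO
Why: Acid-catalysed enol etherification of a cyclic 1,3-dione; methanol adds to the carbonyl remote from the gem-dimethyl group, so the methoxy group lands on the unhindered carbon and the ketone beside CMe2 is kept, and any minor regioisomer is removed by chromatography.

Step 2
Reactants: 2 3-methoxy-6,6-dimethylcyclohex-2-en-1-one
Product: 3 2-methoxy-5,5-dimethylcyclohex-2-ene-1,4-dione
Conditions: Rh2(cap)4 (1 mol %), t-BuOOH (70% aq., 5 equiv), K2CO3, CH2Cl2, rt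
Reagents that add atoms: tert-butyl hydroperoxide, CC(C)(C)OO
Why: Allylic C–H oxidation by tert-butylperoxyl radicals (the known γ-oxidation of enones to ene-1,4-diones); the methylene next to the enol ether carbon is the only activated C–H position, and the quaternary carbon stops the product from tautomerising to a hydroquinone.

Step 3
Reactants: 3 2-methoxy-5,5-dimethylcyclohex-2-ene-1,4-dione; 4 2,2,2-trifluoroethyl formate
Product: 5 (6Z)-6-(hydroxymethylidene)-2-methoxy-5,5-dimethylcyclohex-2-ene-1,4-dione
Conditions: LiN(SiMe3)2 (1.1 equiv), THF, −78 °C; 4 (1.5 equiv), −78 → 0 °C; 1 M HCl
Reagents that add atoms: 2,2,2-trifluoroethyl formate (4), O=COCC(F)(F)F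
Why: Claisen-type C-formylation of the kinetic lithium enolate; C6 holds the only acidic hydrogens of 3, so there is no regiochemical choice, and the product rests as the chelated Z-hydroxymethylene tautomer. Trifluoroethoxide is too poor a nucleophile to exchange with the C2 methoxy group, which is why this formate is preferred to ethyl formate with an alkoxide base.

Step 4
Reactants: 5 (6Z)-6-(hydroxymethylidene)-2-methoxy-5,5-dimethylcyclohex-2-ene-1,4-dione; 6 methyl vinyl ketone
Product: 8 (6R)-2-methoxy-5,5-dimethylspiro[5.5]undeca-2,10-diene-1,4,9-trione, via keto aldehyde 7 (not isolated)
Conditions: 6 (1.5 equiv), 1-[3,5-bis(trifluoromethyl)phenyl]-3-[trans-2-(dimethylamino)cyclohexyl]thiourea (10 mol %, whichever enantiomer delivers (S)-7), toluene, −20 °C; then p-TsOH·H2O (0.3 equiv), toluene, 80 °C, azeotropic removal of water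
Reagents that add atoms: methyl vinyl ketone (6), CC(=O)C=C
Why: The tertiary amine of the catalyst deprotonates the acidic hydroxymethylene ketone 5 and holds the 1,3-dicarbonyl enolate as a hydrogen-bonded ion pair while the thiourea activates the carbonyl of 6; C6, the only nucleophilic carbon, adds to the terminal carbon of 6 (C6–C7 bond) and gives 7 with the quaternary centre. The closest known reaction types are the tertiary amine–thiourea catalysed Michael addition of cyclic β-keto esters and 1,3-diketones to enones and the amine-promoted racemic spiroannulation of α-formyl ketones with 6. C6 is the only new stereocentre and is set in this addition by the catalyst, which must cover one enantiotopic face of the planar enolate; the substrate has no stereocentre but offers two very different flanks at C6 (the flat C1 carbonyl against the CMe2 carbon C5) for the catalyst to read. Acid then enolises the methyl ketone of 7 toward C10 and this enol attacks the aldehyde carbon C11 (C10–C11 bond), closing ring A in the 6-(enolendo)-exo-trig mode; loss of water gives the C10=C11 enone, the only one possible because C6 bears no hydrogen. The step needs C- and not O-alkylation (the O-adduct is reversible), the aldehyde and not the C1 ketone as aldol acceptor (the aldehyde is far more electrophilic and is neither conjugated nor neopentyl), and survival of the C2 methoxy and formyl groups (secured by a tertiary amine catalyst and an acid for the aldol stage, since secondary amines would displace methoxide and alkoxides would deformylate the non-enolisable keto aldehyde 7).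

Step 5
Reactants: 8 (6R)-2-methoxy-5,5-dimethylspiro[5.5]undeca-2,10-diene-1,4,9-trione
Product: 10 (6R,10S)-10-bromo-2-methoxy-5,5-dimethylspiro[5.5]undec-2-ene-1,4,9-trione, via silyl enol ether 9 (not isolated)
Conditions: [(Ph3P)CuH]6 (5 mol %), PhMe2SiH (1.3 equiv), toluene, 0 °C → rt; NBS (1.3 equiv), THF, −78 °C; after work-up Bu4NBr (0.2 equiv), acetone, rt
Reagents that add atoms: N-bromosuccinimide, O=C1CCC(=O)N1Br; dimethyl(phenyl)silane, C[SiH](C)c1ccccc1 (its silicon is held in 9 only)
Why: Copper hydride conjugate reduction of the unhindered cis-disubstituted ring A enone with silyl transfer gives the regiodefined enol ether 9, which NBS brominates at C10 only; the C9=C10 enol ether is what keeps C6 stereogenic, so it is never allowed to equilibrate through a free enolate. Bromine should enter anti to the pseudo-axial C1 carbonyl, and bromide exchange (degenerate SN2) keeps C10 under thermodynamic control, where equatorial bromine cis to C5 is favoured as in 2-bromo-4,4-dialkylcyclohexanones.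

Step 6
Reactants: 10 (6R,10S)-10-bromo-2-methoxy-5,5-dimethylspiro[5.5]undec-2-ene-1,4,9-trione
Product: 11 (6R,10S)-10-bromo-9-hydroxy-2-methoxy-5,5,9-trimethylspiro[5.5]undec-2-ene-1,4-dione (C9 epimers)
Conditions: MeMgBr (1.2 equiv), CH2Cl2–Et2O, −78 °C; sat. aq. NH4Cl at −78 °C
Reagents that add atoms: methylmagnesium bromide, C[Mg]Br
Why: Grignard addition to the most electrophilic and only unhindered carbonyl, the α-bromo ketone C9; the C1 and C4 carbonyls are neopentyl and C4 is deactivated as a vinylogous ester. The cold quench prevents epoxide closure or ring contraction of the bromo alkoxide, and the C9 configuration does not matter because step 7 passes through a planar C9 cation.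

Step 7
Reactants: 11 (6R,10S)-10-bromo-9-hydroxy-2-methoxy-5,5,9-trimethylspiro[5.5]undec-2-ene-1,4-dione (C9 epimers)
Product: 12 (6R,9S,10S)-10-bromo-9-chloro-2-methoxy-5,5,9-trimethylspiro[5.5]undec-2-ene-1,4-dione
Conditions: HCl (g), CH2Cl2, MgSO4, −20 → 0 °C
Reagents that add atoms: hydrogen chloride, Cl
Why: SN1 chlorination with neighbouring-group participation, the classical conversion of a β-bromo alcohol into a vicinal dihalide through a bromonium ion. Ionisation of either C9 epimer gives the same C9–C10 bromonium ion on the face fixed by C10, and chloride opens it at the tertiary carbon anti to bromine, which sets C9 (Cl trans to Br, both equatorial, methyl axial). Anhydrous conditions spare the vinylogous ester.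

Step 8
Reactants: 12 (6R,9S,10S)-10-bromo-9-chloro-2-methoxy-5,5,9-trimethylspiro[5.5]undec-2-ene-1,4-dione
Product: 13 (6S,9S,10S)-10-bromo-9-chloro-2-methoxy-5,5,9-trimethyl-1-methylidenespiro[5.5]undec-2-en-4-one
Conditions: Cp2TiMe2 (2.5 equiv), toluene–THF, 65 °C, dark
Reagents that add atoms: Cp2TiMe2, C[Ti](C)(C1C=CC=C1)C1C=CC=C1
Why: Petasis methylenation (Cp2Ti=CH2 formed by loss of methane, then [2+2] addition to the carbonyl and cycloreversion); the C1 ketone is more electrophilic than the vinylogous ester carbonyl C4. The neutral reagent tolerates the alkyl halides, whose equatorial positions on the locked ring A also disfavour E2 loss of HX.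

Step 9
Reactants: 13 (6S,9S,10S)-10-bromo-9-chloro-2-methoxy-5,5,9-trimethyl-1-methylidenespiro[5.5]undec-2-en-4-one
Product: 14 (6S,9S,10S)-4,10-dibromo-9-chloro-5,5,9-trimethyl-1-methylidenespiro[5.5]undec-3-en-2-one
Conditions: (COBr)2 (1.5 equiv), DMF (cat.), CH2Cl2, 0 °C → rt
Reagents that add atoms: oxalyl bromide, O=C(Br)C(=O)Br
Why: Known conversion of a β-alkoxy enone into a β-bromo enone: oxalyl bromide acylates the C4 carbonyl oxygen, bromide adds to C4 and the oxalyl fragment leaves as CO, CO2 and bromide. The C2 oxocarbenium ion that remains is demethylated by bromide (SN2 at methyl), so bromine ends on C4 and the ketone on C2, as fixed by the position of the methyl ether.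

Step 10
Reactants: 14 (6S,9S,10S)-4,10-dibromo-9-chloro-5,5,9-trimethyl-1-methylidenespiro[5.5]undec-3-en-2-one
Product: 15 (2R,6S,9S,10S)-4,10-dibromo-9-chloro-5,5,9-trimethyl-1-methylidenespiro[5.5]undec-3-en-2-ol
Conditions: (S)-2-methyl-CBS-oxazaborolidine (0.2 equiv), catecholborane (1.5 equiv), toluene, −78 °C
Reagents that add atoms: none
Why: Corey–Bakshi–Shibata reduction: the catalyst binds the carbonyl lone pair on the side of the small flank (C3–H), away from the fully substituted C1, and delivers hydride 1,2 to the face that gives the (2R) alcohol. C2 is set by the reagent, because C6 is too remote and too evenly substituted (C7H2 against C11H2) to direct it; catecholborane does not hydroborate the alkenes at this temperature.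

## Compound list

1 | 4,4-dimethylcyclohexane-1,3-dione | O=C1CC(=O)C(C)(C)CC1 | starting material
2 | 3-methoxy-6,6-dimethylcyclohex-2-en-1-one | COC1=CC(=O)C(C)(C)CC1 | intermediate
3 | 2-methoxy-5,5-dimethylcyclohex-2-ene-1,4-dione | COC1=CC(=O)C(C)(C)CC1=O | intermediate
4 | 2,2,2-trifluoroethyl formate | O=COCC(F)(F)F | starting material
5 | (6Z)-6-(hydroxymethylidene)-2-methoxy-5,5-dimethylcyclohex-2-ene-1,4-dione | COC1=CC(=O)C(C)(C)/C(=C/O)C1=O | intermediate
6 | methyl vinyl ketone (but-3-en-2-one) | CC(=O)C=C | starting material
7 | (1S)-3-methoxy-6,6-dimethyl-2,5-dioxo-1-(3-oxobutyl)cyclohex-3-ene-1-carbaldehyde | COC1=CC(=O)C(C)(C)[C@](C=O)(CCC(C)=O)C1=O | intermediate (not isolated)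
8 | (6R)-2-methoxy-5,5-dimethylspiro[5.5]undeca-2,10-diene-1,4,9-trione | COC1=CC(=O)C(C)(C)[C@]2(CCC(=O)C=C2)C1=O | intermediate
9 | (6R)-9-[dimethyl(phenyl)silyl]oxy-2-methoxy-5,5-dimethylspiro[5.5]undeca-2,9-diene-1,4-dione | COC1=CC(=O)C(C)(C)[C@]2(CCC(O[Si](C)(C)c3ccccc3)=CC2)C1=O | intermediate (not isolated)
10 | (6R,10S)-10-bromo-2-methoxy-5,5-dimethylspiro[5.5]undec-2-ene-1,4,9-trione | COC1=CC(=O)C(C)(C)[C@]2(CCC(=O)[C@@H](Br)C2)C1=O | intermediate
11 | (6R,10S)-10-bromo-9-hydroxy-2-methoxy-5,5,9-trimethylspiro[5.5]undec-2-ene-1,4-dione, C9 epimers (9R expected to predominate, both usable) | COC1=CC(=O)C(C)(C)[C@]2(CCC(C)(O)[C@@H](Br)C2)C1=O | intermediate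
12 | (6R,9S,10S)-10-bromo-9-chloro-2-methoxy-5,5,9-trimethylspiro[5.5]undec-2-ene-1,4-dione | COC1=CC(=O)C(C)(C)[C@]2(CC[C@](C)(Cl)[C@@H](Br)C2)C1=O | intermediate
13 | (6S,9S,10S)-10-bromo-9-chloro-2-methoxy-5,5,9-trimethyl-1-methylidenespiro[5.5]undec-2-en-4-one | COC1=CC(=O)C(C)(C)[C@]2(CC[C@](C)(Cl)[C@@H](Br)C2)C1=C | intermediate
14 | (6S,9S,10S)-4,10-dibromo-9-chloro-5,5,9-trimethyl-1-methylidenespiro[5.5]undec-3-en-2-one | C=C1C(=O)C=C(Br)C(C)(C)[C@]12CC[C@](C)(Cl)[C@@H](Br)C2 | intermediate
15 | (2R,6S,9S,10S)-4,10-dibromo-9-chloro-5,5,9-trimethyl-1-methylidenespiro[5.5]undec-3-en-2-ol | C=C1[C@H](O)C=C(Br)C(C)(C)[C@]12CC[C@](C)(Cl)[C@@H](Br)C2 | target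

## Step count and least certain steps

Total: 10 steps. Longest linear sequence: 10 steps (1 to 15); 4 and 6 are purchased.

**Step 4 (key step).** The most likely failure is weak enantioface discrimination combined with slow bond formation. The nucleophilic carbon sits next to a quaternary carbon, the very acidic formyl ketone may form a tight and poorly organised ion pair with the catalyst, and a reversible addition would erode the selectivity further. The fallback sets out from 5 and 6 and comes back at 8. An achiral tertiary amine (Et3N, THF, rt) promotes the Michael addition to the racemic keto aldehyde F1. The same acid-mediated aldol condensation gives the racemic spiro enone F2. The enantiomers are separated by preparative chromatography on a chiral stationary phase; the (6R) enantiomer is 8 and the (6S) enantiomer F3 is set aside.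

**Step 5.** The most likely failure is hydride delivery to the ring B alkene in competition with ring A, since that alkene is activated by two carbonyl groups even though the methoxy group and the quaternary neighbours deactivate it. Any loss of the enol regiochemistry would also lower the enantiomeric purity. The fallback sets out from 8 and comes back at 10. It replaces the nucleophilic copper hydride by a rhodium silyl hydride whose selectivity is steric: RhCl(PPh3)3 with Et3SiH gives 1,4-hydrosilylation of the disubstituted enone only. The triethylsilyl enol ether F4 is isolated and purified, then brominated with NBS at −78 °C, with the same bromide equilibration at C10.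

**Step 7.** The most likely failure is ionisation without bromine bridging, because the equatorial C–Br bond is not aligned with the departing group. Chloride capture on both faces, loss of a proton to an alkene, or chloride attack at C10 with halogen interchange would follow. The fallback sets out from 8, passes through 9 and comes back at 12, replacing steps 5 to 7. Fluoride-mediated triflation of 9 (Bu4N[Ph3SiF2], PhNTf2) gives enol triflate F5. Stille methylation (Me4Sn, Pd(PPh3)4, LiCl) gives the C9-methyl alkene F6. Bromochlorination with Bu4N[BrCl2] then adds bromine to C10 on the face anti to the pseudo-axial C1 and chloride to the more substituted carbon C9 from the opposite face.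

**Step 8.** The most likely failure is a slow cycloaddition at the neopentyl C1 carbonyl, which would leave time for methylenation of C4 or thermal loss of HCl. The fallback sets out from 12 and comes back at 13 by Peterson olefination in two stages. Me3SiCH2MgCl with CeCl3 at −78 °C adds to C1 to give the β-hydroxy silane F7 (either C1 epimer). A trace of acid (silica gel or catalytic p-TsOH) then eliminates trimethylsilanol toward the only possible alkene, the exocyclic one.

**Step 10.** The most likely failure is poor facial selectivity, because both flanks of the C2 carbonyl are alkenyl carbons and differ only in substitution; conjugate hydride addition at C15 is a second risk. The fallback sets out from 14 and comes back at 15. Luche reduction (NaBH4, CeCl3·7H2O, MeOH, −78 °C) gives 15 together with its C2 epimer F8. The two are separated by chromatography, and F8 is oxidised back to 14 with MnO2 and recycled.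

## Further compounds

F1 | step 4 | racemic 3-methoxy-6,6-dimethyl-2,5-dioxo-1-(3-oxobutyl)cyclohex-3-ene-1-carbaldehyde | COC1=CC(=O)C(C)(C)C(C=O)(CCC(C)=O)C1=O
F2 | step 4 | racemic 2-methoxy-5,5-dimethylspiro[5.5]undeca-2,10-diene-1,4,9-trione | COC1=CC(=O)C(C)(C)C2(CCC(=O)C=C2)C1=O
F3 | step 4 | (6S)-2-methoxy-5,5-dimethylspiro[5.5]undeca-2,10-diene-1,4,9-trione | COC1=CC(=O)C(C)(C)[C@@]2(CCC(=O)C=C2)C1=O
F4 | step 5 | (6R)-2-methoxy-5,5-dimethyl-9-(triethylsilyloxy)spiro[5.5]undeca-2,9-diene-1,4-dione | COC1=CC(=O)C(C)(C)[C@]2(CCC(O[Si](CC)(CC)CC)=CC2)C1=O
F5 | step 7 | (6R)-2-methoxy-5,5-dimethyl-1,4-dioxospiro[5.5]undeca-2,9-dien-9-yl trifluoromethanesulfonate | COC1=CC(=O)C(C)(C)[C@]2(CCC(OS(=O)(=O)C(F)(F)F)=CC2)C1=O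
F6 | step 7 | (6R)-2-methoxy-5,5,9-trimethylspiro[5.5]undeca-2,9-diene-1,4-dione | COC1=CC(=O)C(C)(C)[C@]2(CCC(C)=CC2)C1=O
F7 | step 8 | (6R,9S,10S)-10-bromo-9-chloro-1-hydroxy-2-methoxy-5,5,9-trimethyl-1-[(trimethylsilyl)methyl]spiro[5.5]undec-2-en-4-one (C1 epimers) | COC1=CC(=O)C(C)(C)[C@]2(CC[C@](C)(Cl)[C@@H](Br)C2)C1(O)C[Si](C)(C)C
F8 | step 10 | (2S,6S,9S,10S)-4,10-dibromo-9-chloro-5,5,9-trimethyl-1-methylidenespiro[5.5]undec-3-en-2-ol | C=C1[C@@H](O)C=C(Br)C(C)(C)[C@]12CC[C@](C)(Cl)[C@@H](Br)C2
A1 | alternative 1 | 3-bromo-5-[(3R)-3-[dimethyl(phenyl)silyl]-3-methylpent-4-en-1-yl]-4,4-dimethylcyclohexa-2,5-dien-1-one | O=C1C=C(CC[C@@](C)([Si](C)(C)c2ccccc2)C=C)C(C)(C)C(Br)=C1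
A2 | alternative 1 | (6S)-4-bromo-5,5,9-trimethylspiro[5.5]undeca-3,9-dien-2-one | O=C1C[C@@]2(CCC(C)=CC2)C(C)(C)C(Br)=C1
A3 | alternative 2 | 4,4′-[(5R)-3-bromo-5-[tert-butyl(dimethyl)silyl]oxy-2,2-dimethyl-6-methylidenecyclohex-3-ene-1,1-diyl]bis(butan-2-one) | C=C1[C@H](O[Si](C)(C)C(C)(C)C)C=C(Br)C(C)(C)C1(CCC(C)=O)CCC(C)=O
A4 | alternative 2 | 1-[(2R,6S,9S,10S)-4-bromo-2-[tert-butyl(dimethyl)silyl]oxy-9-hydroxy-5,5,9-trimethyl-1-methylidenespiro[5.5]undec-3-en-10-yl]ethan-1-one | C=C1[C@H](O[Si](C)(C)C(C)(C)C)C=C(Br)C(C)(C)[C@]12CC[C@](C)(O)[C@@H](C(C)=O)C2
A5 | alternative 3 | 4,4-dibromo-1-[8-(prop-1-en-2-yl)-1,4-dioxaspiro[4.5]decan-8-yl]but-3-en-2-one | CC(=C)C1(CC(=O)C=C(Br)Br)CCC2(CC1)OCCO2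
A6 | alternative 3 | 4-bromo-5,5-dimethylspiro[5.5]undec-3-ene-2,9-dione 9-(ethylene ketal) | CC1(C)C(Br)=CC(=O)CC12CCC3(CC2)OCCO3
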